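L is wanted twice in these flasks: E binds it reversibly as X, while J takes it for good as G.

| flask | E | L | J | remark | time |
|---|---|---|---|---|---|
| red | 0.67 M | 1.2 M | 1 M | run made earlier |  |
| grey | 1.5 M | 1.2 M | 1 M | run made earlier |  |
| ochre | 1 M | 0.60 M | 1 M | run made earlier |  |
| flask | 1.0 M | 1.20 M | 1.00 M |  | 15 d |

| run | time / d | X / % | E / % |
|---|---|---|---|
| red | 0.833 | 17.6 | 83.2 |
| red | 2.50 | 12.7 | 87.5 |
| red | 4.00 | 13.8 | 86.3 |
| red | 6.00 | 13.6 | 85.9 |
| red | 10.0 | 14.6 | 86.3 |
| grey | 0.625 | 15.8 | 85.5 |
| grey | 1.25 | 13.2 | 86.7 |
| grey | 2.50 | 9.8 | 89.5 |
| grey | 5.00 | 10.3 | 90.7 |
| grey | 10.0 | 7.9 | 89.7 |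
| ochre | 0.625 | 5.6 | 95.1 |
| ochre | 1.25 | 2.9 | 98.0 |
| ochre | 2.50 | 0 | 99.6 |
| ochre | 5.00 | 1.6 | 100.7 |
| ochre | 10.0 | 0.8 | 100.1 |

(standard deviation of a reading: 1 percentage point)

- the state of affairs at 15 d: stopped, and by what, or still going (it is still moving / forward and back rates have come level / L has run out first / all of E has reacted)
- how much X there is at 15 d, in percent of the E charged

- the numbers in the tables scatter with a standard deviation of 1 percentage point
- steps thought possible: E + L <-> X; J + L -> G
- the reaction counts as stopped when no species that holds the E changes by six tenths of a point or more over the second half of the time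

You can read these runs without integrating anything. In red and grey, L exceeds J by 0.200 M, and X falls early and then stays level from 2.50 d on, well before the flask's 15 d. In ochre, L at 0.60 M is the limiting reagent against J at 1 M, and X reads 0.8% at the last reading. So I take the level as the balance of E and L over the surplus.

Let x be the share of charged E held as X at the level, and s the surplus of L over J as a share of charged E. Free E is then 1 − x, free L is s − x, and x = Kc(1 − x)(s − x), where c is the E charge. The level readings average 13.7% in red and 9.33% in grey. These give K as 1.46 /M and 1.72 /M. Their mean, 1.59 /M, is my reading of the binding constant of the surplus.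

My first way takes the flask's s = 0.200 and the smaller root of that quadratic, which gives x = 11.7%. My second way uses no constant: a straight line between the level amounts of X in red and grey gives 11.1% at this flask's charge. They part by 0.60 percentage points, less than the scatter of one reading, but both lean on the same level readings, so that nearness is no independent check. The line is the one that cheats: the root's curve of X against the E charge is bent, and the straight chord gives 11.1%, less than the root's 11.7%. I commit to the root.

The forecast says that forward and back rates have come level, with X at 11.4%, 0.30 points under my root, on these grounds: “The plateaus show that E + L ⇌ X equilibrates quickly, while J + L → G irreversibly removes L.”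

The flask shows that forward and back rates have come level, with X at 11.4%, as the forecast said.

    E + L ⇌ X (K = 1.50 /M, k = 0.00430 /M/min)
    J + L → G (k = 0.0100 /M/min)

My root from K stood 0.30 points above that value. Now take the neighbouring flask, with J cut to 0.60 M and the other charges held. Its surplus share becomes 0.600, and the same K gives x = 31.3%. That neighbour gives 30.6% of X at 15.0 d, with 69.4% of its E and 24% of its L unbound.

All runs were computed with constants of no real substance.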